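**Retrosynthetic overview**
1. Target 29 ⇐ 26: one CrCl2 operation closes C6–C7 of the ten-membered carbocycle and, by O9→O6 acyl transfer, the trans γ-lactone; the δ-lactone of 26 is a sacrificial template that locks C7 in a cyclic allyl unit and masks 9-OH.
2. 26 ⇐ cis-hydroxy lactone 25 + epoxy acid 3 (Mitsunobu inversion at C8); 3 ⇐ tiglyl alcohol 1 (Sharpless epoxidation, oxidation).
3. δ-Lactone 23 ⇐ RCM of the 2-(chloromethyl)acrylate of 20; 20 ⇐ Brown alkoxyallylboration of Z-enal 16 (sets C8, C9).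
4. 16 ⇐ δ-lactone 13 (Weinreb opening, acetylation, reduction); 13 ⇐ RCM of methacrylate 12 (Z C1=C10) ⇐ Brown allylation of Z-enal 7 (sets C3).
5. 7 ⇐ 3-methylfuran-2(5H)-one 4 (Z C4=C5 from the butenolide). Ring order: oxirane (side chain), δ-lactone 13, δ-lactone 23, then ten-membered ring and γ-lactone together.

Assumption: crude hydroxy amide 5 is carried on after aqueous work-up without purification and is treated as not isolated; 17 and 21 are taken as bought. Germacrane numbering (C1–C15) is used for positions.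

Step 1
Reactants: 1 (E)-2-methylbut-2-en-1-ol
Product: 2 [(2R,3R)-2,3-dimethyloxiran-2-yl]methanol
Conditions: Ti(OiPr)4 (10 mol%), D-(−)-diethyl tartrate (12 mol%), t-BuOOH, 4 Å MS, CH2Cl2, −20 °C
Reagents that add atoms: tert-butyl hydroperoxide, CC(C)(C)OO
Why: Katsuki–Sharpless asymmetric epoxidation with the D-tartrate delivers oxygen to the alkene face that gives the (2R,3R)-epoxide, which fixes both epoxide stereocentres of the side chain with the two methyls cis.

Step 2
Reactants: 2 [(2R,3R)-2,3-dimethyloxiran-2-yl]methanol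
Product: 3 (2S,3R)-2,3-dimethyloxirane-2-carboxylic acid
Conditions: RuCl3·xH2O (2 mol%), NaIO4, MeCN/EtOAc/H2O, 0 °C to rt
Reagents that add atoms: sodium periodate, [Na+].[O-]I(=O)(=O)=O
Why: RuO4 oxidation (RuCl3/NaIO4) takes the primary alcohol to the acid and leaves the epoxide untouched, so only the CIP descriptor at C2 changes.

Step 3
Reactants: 4 3-methylfuran-2(5H)-one
Product: 6 (2Z)-N-methoxy-4-(methoxymethoxy)-N,2-dimethylbut-2-enamide, via hydroxy amide 5 (not isolated)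
Conditions: MeNH(OMe)·HCl, AlMe3, CH2Cl2, 0 °C to rt; aq. potassium sodium tartrate; crude: MOMCl, iPr2NEt, CH2Cl2, 0 °C to rt
Reagents that add atoms: N,O-dimethylhydroxylamine hydrochloride, CNOC.Cl; chloromethyl methyl ether, COCCl
Why: Weinreb aminolysis with the aluminium amide opens the butenolide at the acyl carbon so the ring-enforced Z geometry of the future C4=C5 bond is kept, and MOM etherification of the crude γ-hydroxy amide blocks relactonisation (no stereocentre formed).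

Step 4
Reactants: 6 (2Z)-N-methoxy-4-(methoxymethoxy)-N,2-dimethylbut-2-enamide
Product: 7 (2Z)-4-(methoxymethoxy)-2-methylbut-2-enal
Conditions: iBu2AlH, THF, −78 °C; aq. potassium sodium tartrate
Reagents that add atoms: none
Why: Reduction of a Weinreb amide stops at the aldehyde because the chelated tetrahedral aluminium intermediate collapses only on work-up, and the Z-enal does not isomerise at −78 °C.

Step 5
Reactants: 7 (2Z)-4-(methoxymethoxy)-2-methylbut-2-enal; 8 allylmagnesium bromide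
Product: 10 (4S,5Z)-7-(methoxymethoxy)-5-methylhepta-1,5-dien-4-ol, via B-allyldiisopinocampheylborane 9 (not isolated)
Conditions: 8, (−)-Ipc2BOMe, Et2O, 0 °C to rt; then 7, −78 °C; NaOH, H2O2
Reagents that add atoms: none
Why: Brown asymmetric allylboration, in which the allylborane with Ipc groups from (+)-α-pinene adds through a chair transition state to the si face of the enal and sets C3 as S by reagent control.

Step 6
Reactants: 10 (4S,5Z)-7-(methoxymethoxy)-5-methylhepta-1,5-dien-4-ol; 11 methacryloyl chloride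
Product: 12 (4S,5Z)-7-(methoxymethoxy)-5-methylhepta-1,5-dien-4-yl 2-methylprop-2-enoate
Conditions: Et3N, DMAP (cat.), CH2Cl2, 0 °C
Reagents that add atoms: none
Why: DMAP-catalysed acylation of the secondary allylic alcohol puts the methacrylate (future C9, C10, C14) in place and leaves C3 untouched.

Step 7
Reactants: 12 (4S,5Z)-7-(methoxymethoxy)-5-methylhepta-1,5-dien-4-yl 2-methylprop-2-enoate
Product: 13 (6S)-6-[(2Z)-4-(methoxymethoxy)but-2-en-2-yl]-3-methyl-5,6-dihydro-2H-pyran-2-one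
Conditions: second-generation Grubbs catalyst RuCl2(H2IMes)(PCy3)(=CHPh) (5 mol%), CH2Cl2, 40 °C, 0.01 M
Reagents that add atoms: none
Why: Ring-closing metathesis of the terminal vinyl group with the methacrylate forms the six-membered lactone, whose ring forces the new trisubstituted C1=C10 bond to be Z, while the hindered C4=C5 bond stays out.

Step 8
Reactants: 13 (6S)-6-[(2Z)-4-(methoxymethoxy)but-2-en-2-yl]-3-methyl-5,6-dihydro-2H-pyran-2-one
Product: 15 (2Z,5S,6Z)-5-acetoxy-N-methoxy-8-(methoxymethoxy)-N,2,6-trimethylocta-2,6-dienamide, via aluminium alkoxide 14 (not isolated)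
Conditions: MeNH(OMe)·HCl, AlMe3, CH2Cl2, 0 °C to rt; then pyridine, DMAP, Ac2O, 0 °C (same flask)
Reagents that add atoms: N,O-dimethylhydroxylamine hydrochloride, CNOC.Cl; acetic anhydride, CC(=O)OC(C)=O
Why: Weinreb aminolysis opens the δ-lactone with retention of the Z-enoate geometry and the C3 aluminium alkoxide is acetylated in the same flask (as in reductive acetylation), which installs the 3-acetate with C3 unchanged and prevents relactonisation.

Step 9
Reactants: 15 (2Z,5S,6Z)-5-acetoxy-N-methoxy-8-(methoxymethoxy)-N,2,6-trimethylocta-2,6-dienamide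
Product: 16 (2Z,5S,6Z)-5-acetoxy-8-(methoxymethoxy)-2,6-dimethylocta-2,6-dienal
Conditions: Cp2Zr(H)Cl, THF, rt, 20 min
Reagents that add atoms: none
Why: Schwartz reduction of a tertiary amide gives the aldehyde through a zirconated hemiaminal within minutes and leaves the acetate, the MOM ether and the trisubstituted alkenes alone.

Step 10
Reactants: 16 (2Z,5S,6Z)-5-acetoxy-8-(methoxymethoxy)-2,6-dimethylocta-2,6-dienal; 17 allyl methoxymethyl ether
Product: 20 (3R,4R,5Z,8S,9Z)-4-hydroxy-3,11-bis(methoxymethoxy)-5,9-dimethylundeca-1,5,9-trien-8-yl acetate, via lithiated allyl ether 18 (not isolated), via alkoxyallylborane 19 (not isolated)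
Conditions: 17, s-BuLi, THF, −78 °C; (−)-Ipc2BOMe; BF3·OEt2; then 16, −78 °C; NaBO3·4H2O, THF/H2O
Reagents that add atoms: none
Why: Brown alkoxyallylboration, in which the (Z)-γ-alkoxyallylborane with Ipc groups from (+)-α-pinene adds through a chair transition state to the si face of the enal, sets C9 as R by reagent control and C8 syn to it (8R, inverted in step 15).

Step 11
Reactants: 20 (3R,4R,5Z,8S,9Z)-4-hydroxy-3,11-bis(methoxymethoxy)-5,9-dimethylundeca-1,5,9-trien-8-yl acetate; 21 2-(chloromethyl)acrylic acid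
Product: 22 (3R,4R,5Z,8S,9Z)-8-acetoxy-3,11-bis(methoxymethoxy)-5,9-dimethylundeca-1,5,9-trien-4-yl 2-(chloromethyl)acrylate
Conditions: DCC, DMAP (cat.), CH2Cl2, 0 °C
Reagents that add atoms: none
Why: Steglich esterification acylates the only free hydroxyl (O9) with the unit that becomes C11–C13, without changing any stereocentre.

Step 12
Reactants: 22 (3R,4R,5Z,8S,9Z)-8-acetoxy-3,11-bis(methoxymethoxy)-5,9-dimethylundeca-1,5,9-trien-4-yl 2-(chloromethyl)acrylate
Product: 23 (5R,6R)-6-[(2Z,5S,6Z)-5-acetoxy-8-(methoxymethoxy)-6-methylocta-2,6-dien-2-yl]-3-(chloromethyl)-5-(methoxymethoxy)-5,6-dihydro-2H-pyran-2-one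
Conditions: second-generation Hoveyda–Grubbs catalyst RuCl2(H2IMes)(=CH-C6H4-2-OiPr) (10 mol%), toluene, 80 °C, 5 mM
Reagents that add atoms: none
Why: Ring-closing metathesis of the C8 vinyl group with the acrylate closes the dihydropyranone, which locks C7=C11 with C8 cis to the carbonyl and leaves the allylic chloride on the exocyclic carbon (C8 and C9 untouched, cis on the ring).

Step 13
Reactants: 23 (5R,6R)-6-[(2Z,5S,6Z)-5-acetoxy-8-(methoxymethoxy)-6-methylocta-2,6-dien-2-yl]-3-(chloromethyl)-5-(methoxymethoxy)-5,6-dihydro-2H-pyran-2-one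
Product: 24 (5R,6R)-6-[(2Z,5S,6Z)-5-acetoxy-8-hydroxy-6-methylocta-2,6-dien-2-yl]-3-(chloromethyl)-5-hydroxy-5,6-dihydro-2H-pyran-2-one
Conditions: Me2BBr, CH2Cl2, −78 °C; then THF, sat. NaHCO3
Reagents that add atoms: none
Why: Guindon acetal cleavage, in which Me2BBr opens both MOM groups at −78 °C by bromide attack on the boron-activated O–CH2–O unit and spares the esters, the allylic chloride and the alkenes.

Step 14
Reactants: 24 (5R,6R)-6-[(2Z,5S,6Z)-5-acetoxy-8-hydroxy-6-methylocta-2,6-dien-2-yl]-3-(chloromethyl)-5-hydroxy-5,6-dihydro-2H-pyran-2-one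
Product: 25 (5R,6R)-6-[(2Z,5S,6Z)-5-acetoxy-6-methyl-8-oxoocta-2,6-dien-2-yl]-3-(chloromethyl)-5-hydroxy-5,6-dihydro-2H-pyran-2-one
Conditions: TEMPO (10 mol%), PhI(OAc)2, CH2Cl2, rt
Reagents that add atoms: none
Why: Oxoammonium (TEMPO/PhI(OAc)2) oxidation takes the primary allylic alcohol selectively over the secondary one and gives the Z-enal without isomerisation.

Step 15
Reactants: 25 (5R,6R)-6-[(2Z,5S,6Z)-5-acetoxy-6-methyl-8-oxoocta-2,6-dien-2-yl]-3-(chloromethyl)-5-hydroxy-5,6-dihydro-2H-pyran-2-one; 3 (2S,3R)-2,3-dimethyloxirane-2-carboxylic acid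
Product: 26 (2R,3S)-2-[(2Z,5S,6Z)-5-acetoxy-6-methyl-8-oxoocta-2,6-dien-2-yl]-5-(chloromethyl)-6-oxo-3,6-dihydro-2H-pyran-3-yl (2S,3R)-2,3-dimethyloxirane-2-carboxylate
Conditions: PPh3, DIAD, toluene, 0 °C to rt
Reagents that add atoms: none
Why: Mitsunobu esterification, in which SN2 displacement of the alkoxyphosphonium ion by the carboxylate of 3 inverts C8 (R to S, cis to trans on the lactone) and installs the intact epoxy ester in the same step.

Step 16
Reactants: 26 (2R,3S)-2-[(2Z,5S,6Z)-5-acetoxy-6-methyl-8-oxoocta-2,6-dien-2-yl]-5-(chloromethyl)-6-oxo-3,6-dihydro-2H-pyran-3-yl (2S,3R)-2,3-dimethyloxirane-2-carboxylate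
Product: 29 (1(10)Z,4Z)-3β-acetoxy-9β-hydroxy-8β-[(2S,3R)-2,3-dimethyloxirane-2-carbonyloxy]germacra-1(10),4,11(13)-trien-12,6α-olide (CNP0299903.2), via allylchromium species 27 (not isolated), via bridged chromium alkoxide 28 (not isolated)
Conditions: CrCl2 (10 equiv), THF/DMF (10:1), 2 mM (slow addition), 25 °C; aq. NH4Cl
Reagents that add atoms: none
Why: Proposed new method: CrCl2 reduces the allylic chloride to an allylchromium (trivalent chromium) whose ring-locked γ-carbon C7 adds to the tethered Z-enal in a chair-like Nozaki–Hiyama–Kishi transition state on the lactone face that carries the C9 side chain and is anti to the C8 ester (7S), with the enal substituent equatorial (anti adduct, 6R), and the C6 chromium alkoxide then attacks the bridging δ-lactone carbonyl in a 5-exo acyl transfer that forms the trans α-methylene-γ-lactone and frees 9-OH, the closest known reactions being CrCl2 allylation/lactonisation with 2-(halomethyl)acrylates and 3-(bromomethyl)furan-2(5H)-ones and chromium Barbier macrocyclisations to germacranolides.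

**Compound list**
1 | (E)-2-methylbut-2-en-1-ol | C/C=C(\C)CO | starting material
2 | [(2R,3R)-2,3-dimethyloxiran-2-yl]methanol | OC[C@@]1(C)O[C@@H]1C | intermediate
3 | (2S,3R)-2,3-dimethyloxirane-2-carboxylic acid | OC(=O)[C@@]1(C)O[C@@H]1C | intermediate
4 | 3-methylfuran-2(5H)-one | CC1=CCOC1=O | starting material
5 | (2Z)-4-hydroxy-N-methoxy-N,2-dimethylbut-2-enamide (not isolated) | CON(C)C(=O)/C(C)=C\CO | intermediate
6 | (2Z)-N-methoxy-4-(methoxymethoxy)-N,2-dimethylbut-2-enamide | CON(C)C(=O)/C(C)=C\COCOC | intermediate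
7 | (2Z)-4-(methoxymethoxy)-2-methylbut-2-enal | O=C/C(C)=C\COCOC | intermediate
8 | allylmagnesium bromide | C=CC[Mg]Br | starting material
9 | B-allyldiisopinocampheylborane, Ipc from (+)-α-pinene (not isolated) | C=CCB([C@@H]1C[C@@H]2C[C@@H](C2(C)C)[C@H]1C)[C@@H]1C[C@@H]2C[C@@H](C2(C)C)[C@H]1C | intermediate
10 | (4S,5Z)-7-(methoxymethoxy)-5-methylhepta-1,5-dien-4-ol | C=CC[C@H](O)/C(C)=C\COCOC | intermediate
11 | methacryloyl chloride | C=C(C)C(Cl)=O | starting material
12 | (4S,5Z)-7-(methoxymethoxy)-5-methylhepta-1,5-dien-4-yl 2-methylprop-2-enoate | C=CC[C@H](OC(=O)C(C)=C)/C(C)=C\COCOC | intermediate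
13 | (6S)-6-[(2Z)-4-(methoxymethoxy)but-2-en-2-yl]-3-methyl-5,6-dihydro-2H-pyran-2-one | CC1=CC[C@H](OC1=O)/C(C)=C\COCOC | intermediate
14 | chloro(methyl)aluminium alkoxide of (2Z,5S,6Z)-5-hydroxy-N-methoxy-8-(methoxymethoxy)-N,2,6-trimethylocta-2,6-dienamide (not isolated) | CON(C)C(=O)/C(C)=C\C[C@H](O[Al](C)Cl)/C(C)=C\COCOC | intermediate
15 | (2Z,5S,6Z)-5-acetoxy-N-methoxy-8-(methoxymethoxy)-N,2,6-trimethylocta-2,6-dienamide | CON(C)C(=O)/C(C)=C\C[C@H](OC(C)=O)/C(C)=C\COCOC | intermediate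
16 | (2Z,5S,6Z)-5-acetoxy-8-(methoxymethoxy)-2,6-dimethylocta-2,6-dienal | O=C/C(C)=C\C[C@H](OC(C)=O)/C(C)=C\COCOC | intermediate
17 | allyl methoxymethyl ether | C=CCOCOC | starting material
18 | (Z)-3-(methoxymethoxy)allyllithium (not isolated) | [Li]C/C=C\OCOC | intermediate
19 | [(Z)-3-(methoxymethoxy)allyl]diisopinocampheylborane, Ipc from (+)-α-pinene (not isolated) | COCO/C=C\CB([C@@H]1C[C@@H]2C[C@@H](C2(C)C)[C@H]1C)[C@@H]1C[C@@H]2C[C@@H](C2(C)C)[C@H]1C | intermediate
20 | (3R,4R,5Z,8S,9Z)-4-hydroxy-3,11-bis(methoxymethoxy)-5,9-dimethylundeca-1,5,9-trien-8-yl acetate | C=C[C@@H](OCOC)[C@H](O)/C(C)=C\C[C@H](OC(C)=O)/C(C)=C\COCOC | intermediate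
21 | 2-(chloromethyl)acrylic acid | C=C(CCl)C(O)=O | starting material
22 | (3R,4R,5Z,8S,9Z)-8-acetoxy-3,11-bis(methoxymethoxy)-5,9-dimethylundeca-1,5,9-trien-4-yl 2-(chloromethyl)acrylate | C=C[C@@H](OCOC)[C@H](OC(=O)C(=C)CCl)/C(C)=C\C[C@H](OC(C)=O)/C(C)=C\COCOC | intermediate
23 | (5R,6R)-6-[(2Z,5S,6Z)-5-acetoxy-8-(methoxymethoxy)-6-methylocta-2,6-dien-2-yl]-3-(chloromethyl)-5-(methoxymethoxy)-5,6-dihydro-2H-pyran-2-one | O=C1O[C@H](/C(C)=C\C[C@H](OC(C)=O)/C(C)=C\COCOC)[C@H](OCOC)C=C1CCl | intermediate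
24 | (5R,6R)-6-[(2Z,5S,6Z)-5-acetoxy-8-hydroxy-6-methylocta-2,6-dien-2-yl]-3-(chloromethyl)-5-hydroxy-5,6-dihydro-2H-pyran-2-one | O=C1O[C@H](/C(C)=C\C[C@H](OC(C)=O)/C(C)=C\CO)[C@H](O)C=C1CCl | intermediate
25 | (5R,6R)-6-[(2Z,5S,6Z)-5-acetoxy-6-methyl-8-oxoocta-2,6-dien-2-yl]-3-(chloromethyl)-5-hydroxy-5,6-dihydro-2H-pyran-2-one | O=C1O[C@H](/C(C)=C\C[C@H](OC(C)=O)/C(C)=C\C=O)[C@H](O)C=C1CCl | intermediate
26 | (2R,3S)-2-[(2Z,5S,6Z)-5-acetoxy-6-methyl-8-oxoocta-2,6-dien-2-yl]-5-(chloromethyl)-6-oxo-3,6-dihydro-2H-pyran-3-yl (2S,3R)-2,3-dimethyloxirane-2-carboxylate | O=C1O[C@H](/C(C)=C\C[C@H](OC(C)=O)/C(C)=C\C=O)[C@@H](OC(=O)[C@@]2(C)O[C@@H]2C)C=C1CCl | intermediate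
27 | allylchromium dichloride of 26 (C13–CrCl2 in place of C13–Cl; not isolated) | O=C1O[C@H](/C(C)=C\C[C@H](OC(C)=O)/C(C)=C\C=O)[C@@H](OC(=O)[C@@]2(C)O[C@@H]2C)C=C1C[Cr](Cl)Cl | intermediate
28 | (1(10)Z,4Z)-3β-acetoxy-6α-(dichlorochromiooxy)-8β-[(2S,3R)-2,3-dimethyloxirane-2-carbonyloxy]germacra-1(10),4,11(13)-trien-12,9β-olide (not isolated) | C=C1C(=O)O[C@@H]2/C(C)=C\C[C@H](OC(C)=O)/C(C)=C\[C@@H](O[Cr](Cl)Cl)[C@H]1[C@@H]2OC(=O)[C@@]3(C)O[C@@H]3C | intermediate
29 | (1(10)Z,4Z)-3β-acetoxy-9β-hydroxy-8β-[(2S,3R)-2,3-dimethyloxirane-2-carbonyloxy]germacra-1(10),4,11(13)-trien-12,6α-olide (3S,6R,7S,8S,9R) | C=C1C(=O)O[C@@H]2/C=C(/C)[C@@H](OC(C)=O)C/C=C(/C)[C@@H](O)[C@@H](OC(=O)[C@@]3(C)O[C@@H]3C)[C@@H]12 | target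

**Step count:** 16 steps in total. Longest linear sequence: 14 steps (steps 3–16, from 4); the side chain (steps 1–2) joins at step 15.

**Steps most likely to fail**

Step 16. The allylchromium may lose the C8 ester by vinylogous β-elimination before the slow ten-membered ring closure, CrCl2 may attack the epoxy ester, the C6 epimer may form, or the acyl transfer may stop at the bridged lactone. The fallback sets out from 26: base-free borylation (B2pin2, Pd(dba)2 cat., toluene, 50 °C) gives the pinacol allylboronate F1. Heating F1 at 2 mM in toluene (80 °C, or Sc(OTf)3 cat. at rt) closes the ring by a closed six-membered allylboration with no carbon–metal bond that can eliminate, and NaHCO3 work-up gives the bridged hydroxy δ-lactone F2. CSA (cat.) in CH2Cl2 then moves the acyl group from O9 to O6 and the route is back at 29.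

Step 15. The hindered α-quaternary acid 3 may displace too slowly, so that the activated alcohol eliminates to the 2-pyranone.

Step 12. RCM to a trisubstituted, electron-poor alkene next to an allylic ether may stall. The fallback sets out from 20: acryloyl chloride/Et3N gives the acrylate F3, whose RCM (same Ru catalyst, disubstituted alkene) gives the 3-unsubstituted dihydropyranone F4. Morita–Baylis–Hillman hydroxymethylation (aq. CH2O, PMe3, THF) gives the 3-(hydroxymethyl) lactone F5, and MsCl/Et3N followed by LiCl returns to 23.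

**Further compounds**
F1 | step 16 | (2R,3S)-2-[(2Z,5S,6Z)-5-acetoxy-6-methyl-8-oxoocta-2,6-dien-2-yl]-6-oxo-5-[(4,4,5,5-tetramethyl-1,3,2-dioxaborolan-2-yl)methyl]-3,6-dihydro-2H-pyran-3-yl (2S,3R)-2,3-dimethyloxirane-2-carboxylate | O=C1O[C@H](/C(C)=C\C[C@H](OC(C)=O)/C(C)=C\C=O)[C@@H](OC(=O)[C@@]2(C)O[C@@H]2C)C=C1CB1OC(C)(C)C(C)(C)O1
F2 | step 16 | (1(10)Z,4Z)-3β-acetoxy-6α-hydroxy-8β-[(2S,3R)-2,3-dimethyloxirane-2-carbonyloxy]germacra-1(10),4,11(13)-trien-12,9β-olide | C=C1C(=O)O[C@@H]2/C(C)=C\C[C@H](OC(C)=O)/C(C)=C\[C@@H](O)[C@H]1[C@@H]2OC(=O)[C@@]3(C)O[C@@H]3C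
F3 | step 12 | (3R,4R,5Z,8S,9Z)-8-acetoxy-3,11-bis(methoxymethoxy)-5,9-dimethylundeca-1,5,9-trien-4-yl acrylate | C=C[C@@H](OCOC)[C@H](OC(=O)C=C)/C(C)=C\C[C@H](OC(C)=O)/C(C)=C\COCOC
F4 | step 12 | (5R,6R)-6-[(2Z,5S,6Z)-5-acetoxy-8-(methoxymethoxy)-6-methylocta-2,6-dien-2-yl]-5-(methoxymethoxy)-5,6-dihydro-2H-pyran-2-one | O=C1O[C@H](/C(C)=C\C[C@H](OC(C)=O)/C(C)=C\COCOC)[C@H](OCOC)C=C1
F5 | step 12 | (5R,6R)-6-[(2Z,5S,6Z)-5-acetoxy-8-(methoxymethoxy)-6-methylocta-2,6-dien-2-yl]-3-(hydroxymethyl)-5-(methoxymethoxy)-5,6-dihydro-2H-pyran-2-one | O=C1O[C@H](/C(C)=C\C[C@H](OC(C)=O)/C(C)=C\COCOC)[C@H](OCOC)C=C1CO
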